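If the next run was to be judged on solvolysis product, the choice lay between feeding first nucleophile, feeding starting material, or charging both at the start, and I wanted one number to choose by.

common to all: gas 0.95 mM (held)

| run | starting material | first nucleophile | remark | time |
|---|---|---|---|---|
| teal | 10 mM | 10.5 mM | run made earlier |  |
| ochre | 5 mM | 10.5 mM | run made earlier |  |
| Monday's | 10 mM | 10.5 mM (fed, over 8.0 h) | all else is in the flask from the start; the feed brings no volume worth counting | 20 h |
| Saturday's | 10 mM | 10.5 mM | everything together at the start | 20 h |
| Sunday's | 10 mM (fed, over 8.0 h) | 10.5 mM | all else is in the flask from the start; the feed brings no volume worth counting | 20 h |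

| run | time / h | solvolysis product / % | target / % |
|---|---|---|---|
| teal | 1.50 | 41.5 | 40.6 |
| teal | 3.00 | 42.1 | 43.4 |
| teal | 6.00 | 41.3 | 42.3 |
| teal | 10.0 | 43.7 | 42.6 |
| teal | 20.0 | 43.3 | 44.0 |
| ochre | 0.333 | 10.9 | 15.1 |
| ochre | 0.667 | 24.8 | 28.2 |
| ochre | 1.00 | 29.3 | 35.6 |
| ochre | 2.00 | 38.7 | 42.3 |
| ochre | 4.00 | 37.4 | 45.2 |

(standard deviation of a reading: 1 percentage point)

- at the start none of the gas is in solution
- a reading or a percentage of target counts all its forms, free or not

- the flask with the highest amount of solvolysis product, in percent of the starting material charged ("all alike" if they lie within 1.5 percentage points) (Monday's / Saturday's / Sunday's / all alike)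
- final solvolysis product, as a percentage of the starting material charged, in Monday's
- final solvolysis product, as a percentage of the starting material charged, in Saturday's
- final solvolysis product, as a percentage of the starting material charged, in Sunday's

I assumed that both products come from one intermediate. Solvolysis product made per target made then equals K/[first nucleophile], so with a batch charge the solvolysis product is K·ln([first nucleophile] at the start/[first nucleophile] at the end). The last teal reading gives 7.97 mM, and the last ochre reading, from a different charge, gives 7.72 mM. I called K the partition concentration, the [first nucleophile] at which target and solvolysis product form equally fast; it is a selectivity factor in concentration units.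

Then I compared rates at one moment. In the ochre run 53.0% of products stood at 0.667 h, out of 82.6% at the last reading. By that time Monday's feed had brought 0.875 mM, and free [first nucleophile] can be no more than the amount fed, so by my reckoning solvolysis product would form at least 9.11 times as fast as target. That comparison drifts as the feed goes on: K over the amount fed is down to 1.52 at the 4.00 h of the last ochre reading, and the amount fed reaches K at 6.07 h, later than that reading. Saturday's and Sunday's start with [first nucleophile] at 10.5 mM, above K. I therefore expected Monday's to stand highest, and it was the recipe to leave out if target was wanted.

The forecast also named Monday's: 77% (68% to 84%) there, 42.5% (40.5% to 44.5%) in Saturday's and 42.5% (37% to 48%) in Sunday's. Of the part not read, 12.7% in teal, it wrote “I treat that loss as a fixed fraction”.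

    intermediate → solvolysis product (k = 0.0570 min⁻¹)
    second nucleophile + intermediate → other capture product (k = 80.0 M⁻¹ min⁻¹)
    first nucleophile + intermediate → target (k = 7.00 M⁻¹ min⁻¹)
    gas ⇌ second nucleophile, rate k4*(csat - [second nucleophile]) (kL = 0.0230 min⁻¹)
    starting material → intermediate (k = 0.0280 min⁻¹)
    crystals ⇌ target, rate k6*(cs6 - [target]) while solid is left; crystals form when [target] > cs6 (solubility = 3.40 mM, k = 0.350 min⁻¹)

The flasks gave 75.6% in Monday's, 43.0% in Saturday's and 33.5% in Sunday's. In Monday's at 0.413 h the intermediate's half-life by first nucleophile was 3.6 h, far longer than the 0.20 h by solvolysis in Saturday's, and K turns Monday's final 75.6% against 6.89% of target into a [first nucleophile], averaged over the turnover of the intermediate, of about 0.726 mM. In Sunday's, K with the 35.4% of target gives 32.8% of solvolysis product against the 33.5% found, while other capture product stood at 31.1% against 13.9% in Saturday's.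

All runs stem from a simulated flask on assumed constants, and the scatter is random.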